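**Retrosynthetic overview**
1. 16 ⇒ 15 ⇒ 13: the last two steps are N–O cleavage at C9 and senecioylation of the only free hydroxyl (C6).
2. 13 ⇒ 11 (key step, one flask): metathesis forms C7=C11 and closes the lactone ring as a bromobutenolide. An allylchromium addition to the epoxy aldehyde then forms C6–C7 and closes the ten-membered ring.
3. 11 ⇒ 6 + 10: Felkin vinyl addition (C8), Sharpless epoxidation (C4, C5), primary-selective oxidation, esterification.
4. 6 ⇒ 3: desymmetrising mono-oxidation, asymmetric transfer hydrogenation (C10), α-oxyamination (C9).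
5. 3 ⇒ 1: twofold carboalumination/hydroxymethylation of hepta-1,6-diyne. Ring order: epoxide, then lactone, then carbocycle.

Assumption: germacrane-type locants are used only as labels (C4/C5 epoxide carbons with C4 bearing CH3, C6 ester carbon, C7 ring fusion, C8 lactone carbinol, C9 carbinol, C10 CH(CH3), C1–C3 the three CH2, C11–C13 acrylate unit); "TMP-oxy" means (2,2,6,6-tetramethylpiperidin-1-yl)oxy; the sense of induction of each chiral catalyst is taken from its closest known substrate class, and the other catalyst enantiomer is used if it proves opposite.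

Step 1
Reactants: 1 hepta-1,6-diyne
Product: 3 (2E,7E)-3,7-dimethylnona-2,7-diene-1,9-diol, via bis-alkenylalane 2 (not isolated)
Conditions: Me3Al (4.5 equiv), Cp2ZrCl2 (40 mol %), CH2Cl2, 0 to 23 °C; then n-BuLi (2.2 equiv), THF, −78 °C; (CH2O)n, −78 to 23 °C; aq. Rochelle salt
Reagents that add atoms: trimethylaluminium C[Al](C)C; paraformaldehyde, reacting as formaldehyde C=O
Why: Negishi zirconium-catalysed carboalumination adds CH3 and Al syn to each terminal alkyne with Al at the terminus, so hydroxymethylation of the derived alanate gives both trisubstituted alkenes as E in a symmetric product that already holds C1–C6, C8–C10 and both methyl groups.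

Step 2
Reactants: 3 (2E,7E)-3,7-dimethylnona-2,7-diene-1,9-diol
Product: 4 (2E,7E)-9-hydroxy-3,7-dimethylnona-2,7-dienal
Conditions: activated MnO2 (5 equiv), CH2Cl2, 0 °C, stopped near half conversion; recovered 3 recycled
Reagents that add atoms: none
Why: MnO2 allylic alcohol oxidation of a diol with two identical ends can give only one mono-aldehyde, so a statistical run with recycling differentiates the termini in one step without a protecting group and without forming a stereocenter.

Step 3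
Reactants: 4 (2E,7E)-9-hydroxy-3,7-dimethylnona-2,7-dienal
Product: 5 (3R,7E)-9-hydroxy-3,7-dimethylnon-7-enal
Conditions: morpholinium salt of (R)-3,3′-bis(2,4,6-triisopropylphenyl)-1,1′-binaphthyl-2,2′-diyl hydrogen phosphate (20 mol %), diethyl 2,6-dimethyl-1,4-dihydropyridine-3,5-dicarboxylate (1.1 equiv), 1,4-dioxane, 50 °C
Reagents that add atoms: none
Why: Iminium-type organocatalytic transfer hydrogenation under asymmetric counteranion-directed catalysis delivers hydride from the Hantzsch ester to one face of the β-methyl-β-alkyl enal, which sets C10 as R in the same sense as citral to (R)-citronellal and leaves the unactivated allylic-alcohol alkene untouched.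

Step 4
Reactants: 5 (3R,7E)-9-hydroxy-3,7-dimethylnon-7-enal
Product: 6 (2R,3R,7E)-9-hydroxy-3,7-dimethyl-2-(TMP-oxy)non-7-enal
Conditions: TEMPO (1.2 equiv), CuCl2 (10 mol %), (5R)-5-benzyl-2,2,3-trimethylimidazolidin-4-one·TFA (20 mol %), air, acetone, −10 °C
Reagents that add atoms: TEMPO CC1(C)CCCC(C)(C)N1[O]
Why: Enantioselective aldehyde α-oxyamination (enamine catalysis merged with CuCl2/TEMPO) transfers the aminoxyl oxygen to the open face of the chiral enamine, which sets C9 as R under catalyst control, gives a configurationally stable aldehyde that carries a bulky non-chelating protecting group, and in its base-free acidic medium keeps copper-alkoxide oxidation of the allylic alcohol slow.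

Step 5
Reactants: 6 (2R,3R,7E)-9-hydroxy-3,7-dimethyl-2-(TMP-oxy)non-7-enal
Product: 7 (3S,4R,5R,9E)-5,9-dimethyl-4-(TMP-oxy)undeca-1,9-diene-3,11-diol
Conditions: CH2=CHMgBr (2.5 equiv), THF, −78 °C; aq. NH4Cl
Reagents that add atoms: vinylmagnesium bromide C=C[Mg]Br
Why: Grignard 1,2-addition follows the polar Felkin–Anh model because the hindered O-TMP group cannot chelate and stands anti to the incoming vinyl group, which sets C8 as S (8,9-anti), while the first equivalent only deprotonates the remote primary alcohol.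

Step 6
Reactants: 7 (3S,4R,5R,9E)-5,9-dimethyl-4-(TMP-oxy)undeca-1,9-diene-3,11-diol
Product: 8 (3S,4R,5R)-8-[(2R,3R)-3-(hydroxymethyl)-2-methyloxiran-2-yl]-5-methyl-4-(TMP-oxy)oct-1-en-3-ol
Conditions: Ti(OiPr)4 (20 mol %), D-(−)-diethyl tartrate (24 mol %), t-BuOOH (1.2 equiv), 4 Å molecular sieves, CH2Cl2, −25 °C
Reagents that add atoms: tert-butyl hydroperoxide CC(C)(C)OO
Why: Katsuki–Sharpless asymmetric epoxidation with the D-(−)-tartrate gives the (2R,3R)-epoxy alcohol of a geraniol-type E-alkene, which sets C4 and C5 by reagent control as a trans epoxide, and the trisubstituted primary allylic alcohol reacts far faster than the hindered monosubstituted vinyl carbinol.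

Step 7
Reactants: 8 (3S,4R,5R)-8-[(2R,3R)-3-(hydroxymethyl)-2-methyloxiran-2-yl]-5-methyl-4-(TMP-oxy)oct-1-en-3-ol
Product: 9 (2S,3R)-3-[(4R,5R,6S)-6-hydroxy-4-methyl-5-(TMP-oxy)oct-7-en-1-yl]-3-methyloxirane-2-carbaldehyde
Conditions: TEMPO (10 mol %), PhI(OAc)2 (1.1 equiv), CH2Cl2, 0 to 23 °C
Reagents that add atoms: none
Why: Oxoammonium-catalysed (TEMPO/PhI(OAc)2) oxidation is strongly selective for the unhindered primary alcohol over the crowded secondary one and is mild enough for epoxy aldehydes, so no stereocenter changes (the C5 descriptor changes only through CIP ranking).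

Step 8
Reactants: 9 (2S,3R)-3-[(4R,5R,6S)-6-hydroxy-4-methyl-5-(TMP-oxy)oct-7-en-1-yl]-3-methyloxirane-2-carbaldehyde; 10 2-(bromomethyl)prop-2-enoic acid
Product: 11 (3S,4R,5R)-8-[(2R,3S)-3-formyl-2-methyloxiran-2-yl]-5-methyl-4-(TMP-oxy)oct-1-en-3-yl 2-(bromomethyl)prop-2-enoate
Conditions: DCC (1.3 equiv), DMAP (5 mol %), CH2Cl2, 0 °C
Reagents that add atoms: none
Why: Steglich esterification acylates the only hydroxyl group with retention at C8 and brings in C11, C12 and C13, and the low DMAP loading and temperature limit SN2′ attack on the allylic bromide.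

Step 9
Reactants: 11 (3S,4R,5R)-8-[(2R,3S)-3-formyl-2-methyloxiran-2-yl]-5-methyl-4-(TMP-oxy)oct-1-en-3-yl 2-(bromomethyl)prop-2-enoate
Product: 13 (4R,5R,6R,7R,8S,9R,10R)-4,5-epoxy-6-hydroxy-9-(TMP-oxy)germacr-11(13)-en-12,8-olide, via bromobutenolide 12 (not isolated)
Conditions: second-generation Hoveyda–Grubbs catalyst (5 mol %), CH2Cl2 (3 mM), 40 °C, 4 h; then THF, CrCl2 (8 equiv), 23 °C, 16 h; aqueous work-up
Reagents that add atoms: none
Why: Proposed new method: ring-closing metathesis of the vinyl carbinol acrylate (closest known type: acrylate metathesis to butenolides) first closes the lactone ring as 12, and in the same dilute flask divalent chromium converts its allylic bromide into an allylchromium species that adds through C7 (SE2′) to the epoxy aldehyde in a Nozaki–Hiyama–Kishi macrocyclisation (closest known types: CrCl2 closure of ten-membered germacrane rings at this bond and Barbier additions of 3-(bromomethyl)furan-2(5H)-one to aldehydes), where attack anti to the C8 side chain sets C7 (trans lactone), the ring-locked E-type allyl geometry in a chair transition state sets C6 anti to C7, this sense coincides with Felkin–Anh attack on the epoxy aldehyde (5,6-erythro, which peripheral epoxidation of a preformed macrocycle would not give), and the in-plane C8–O bond of the butenolide resists the 1,4-elimination that an open-chain acyloxy allylmetal would suffer.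

Step 10
Reactants: 13 (4R,5R,6R,7R,8S,9R,10R)-4,5-epoxy-6-hydroxy-9-(TMP-oxy)germacr-11(13)-en-12,8-olide; 14 3-methylbut-2-enoyl chloride
Product: 15 (4R,5R,6R,7R,8S,9R,10R)-4,5-epoxy-6-(3-methylbut-2-enoyloxy)-9-(TMP-oxy)germacr-11(13)-en-12,8-olide
Conditions: pyridine (3 equiv), DMAP (10 mol %), CH2Cl2, 0 to 23 °C
Reagents that add atoms: none
Why: DMAP-catalysed acylation meets a single free hydroxyl (C6) and proceeds with retention, and pyridine instead of a trialkylamine avoids the vinylketene pathway that would deconjugate the senecioate.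

Step 11
Reactants: 15 (4R,5R,6R,7R,8S,9R,10R)-4,5-epoxy-6-(3-methylbut-2-enoyloxy)-9-(TMP-oxy)germacr-11(13)-en-12,8-olide
Product: 16 (4R,5R,6R,7S,8S,9R,10R)-4,5-epoxy-9-hydroxy-6-(3-methylbut-2-enoyloxy)germacr-11(13)-en-12,8-olide (CNP0119422.1)
Conditions: Zn dust (20 equiv), AcOH/THF/H2O 3:1:1, 23 to 40 °C
Reagents that add atoms: none
Why: Reductive N–O cleavage of the alkoxyamine by zinc in acetic acid frees the C9 hydroxyl with retention, does not reduce simple acrylates or enoates, is too weakly acidic to open the epoxide quickly, and releases an amine too hindered to add to the α-methylene lactone (the C7 descriptor changes only through CIP ranking).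

**Compound list**
1 | hepta-1,6-diyne | C#CCCCC#C | starting material
2 | (1E,6E)-1,7-bis(dimethylalumanyl)-2,6-dimethylhepta-1,6-diene | C[Al](C)/C=C(\C)CCC/C(C)=C/[Al](C)C | intermediate
3 | (2E,7E)-3,7-dimethylnona-2,7-diene-1,9-diol | OC/C=C(\C)CCC/C(C)=C/CO | intermediate
4 | (2E,7E)-9-hydroxy-3,7-dimethylnona-2,7-dienal | OC/C=C(\C)CCC/C(C)=C/C=O | intermediate
5 | (3R,7E)-9-hydroxy-3,7-dimethylnon-7-enal | OC/C=C(\C)CCC[C@@H](C)CC=O | intermediate
6 | (2R,3R,7E)-9-hydroxy-3,7-dimethyl-2-[(2,2,6,6-tetramethylpiperidin-1-yl)oxy]non-7-enal | OC/C=C(\C)CCC[C@@H](C)[C@@H](ON1C(C)(C)CCCC1(C)C)C=O | intermediate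
7 | (3S,4R,5R,9E)-5,9-dimethyl-4-[(2,2,6,6-tetramethylpiperidin-1-yl)oxy]undeca-1,9-diene-3,11-diol | OC/C=C(\C)CCC[C@@H](C)[C@@H](ON1C(C)(C)CCCC1(C)C)[C@@H](O)C=C | intermediate
8 | (3S,4R,5R)-8-[(2R,3R)-3-(hydroxymethyl)-2-methyloxiran-2-yl]-5-methyl-4-[(2,2,6,6-tetramethylpiperidin-1-yl)oxy]oct-1-en-3-ol | OC[C@H]1O[C@]1(C)CCC[C@@H](C)[C@@H](ON2C(C)(C)CCCC2(C)C)[C@@H](O)C=C | intermediate
9 | (2S,3R)-3-{(4R,5R,6S)-6-hydroxy-4-methyl-5-[(2,2,6,6-tetramethylpiperidin-1-yl)oxy]oct-7-en-1-yl}-3-methyloxirane-2-carbaldehyde | O=C[C@H]1O[C@]1(C)CCC[C@@H](C)[C@@H](ON2C(C)(C)CCCC2(C)C)[C@@H](O)C=C | intermediate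
10 | 2-(bromomethyl)prop-2-enoic acid | OC(=O)C(=C)CBr | starting material
11 | (3S,4R,5R)-8-[(2R,3S)-3-formyl-2-methyloxiran-2-yl]-5-methyl-4-[(2,2,6,6-tetramethylpiperidin-1-yl)oxy]oct-1-en-3-yl 2-(bromomethyl)prop-2-enoate | O=C[C@H]1O[C@]1(C)CCC[C@@H](C)[C@@H](ON2C(C)(C)CCCC2(C)C)[C@@H](OC(=O)C(=C)CBr)C=C | intermediate
12 | (2S,3R)-3-{(4R,5R)-5-[(2S)-4-(bromomethyl)-5-oxo-2,5-dihydrofuran-2-yl]-4-methyl-5-[(2,2,6,6-tetramethylpiperidin-1-yl)oxy]pentyl}-3-methyloxirane-2-carbaldehyde | O=C[C@H]1O[C@]1(C)CCC[C@@H](C)[C@@H](ON2C(C)(C)CCCC2(C)C)[C@H]3OC(=O)C(CBr)=C3 | intermediate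
13 | (4R,5R,6R,7R,8S,9R,10R)-4,5-epoxy-6-hydroxy-9-[(2,2,6,6-tetramethylpiperidin-1-yl)oxy]germacr-11(13)-en-12,8-olide (trans-fused lactone, trans epoxide) | C=C1C(=O)O[C@@H]2[C@H](ON3C(C)(C)CCCC3(C)C)[C@H](C)CCC[C@@]4(C)O[C@@H]4[C@H](O)[C@@H]12 | intermediate
14 | 3-methylbut-2-enoyl chloride | CC(C)=CC(=O)Cl | starting material
15 | (4R,5R,6R,7R,8S,9R,10R)-4,5-epoxy-6-(3-methylbut-2-enoyloxy)-9-[(2,2,6,6-tetramethylpiperidin-1-yl)oxy]germacr-11(13)-en-12,8-olide | C=C1C(=O)O[C@@H]2[C@H](ON3C(C)(C)CCCC3(C)C)[C@H](C)CCC[C@@]4(C)O[C@@H]4[C@H](OC(=O)C=C(C)C)[C@@H]12 | intermediate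
16 | (4R,5R,6R,7S,8S,9R,10R)-4,5-epoxy-9-hydroxy-6-(3-methylbut-2-enoyloxy)germacr-11(13)-en-12,8-olide, CNP0119422.1 | C=C1C(=O)O[C@@H]2[C@H](O)[C@H](C)CCC[C@@]3(C)O[C@@H]3[C@H](OC(=O)C=C(C)C)[C@@H]12 | target

**Total step count:** 11. **Longest linear sequence:** 11 (1 to 16).

**The three steps most likely to fail**

Step 9 (ring closure on a fragile epoxy aldehyde, ten-membered ring). The fallback sets out from 7 and comes back at 13, and it moves the epoxide behind the ring closure.
- MnO2 oxidises only the primary allylic alcohol of 7 to enal alcohol F1.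
- DCC coupling with 10 gives enal ester F2.
- Metathesis gives the isolated bromobutenolide enal F3.
- CrCl2 at high dilution closes the ring onto the sturdier enal to give macrocyclic allylic alcohol F4. C7 and C6 are still set by the butenolide face and the chair transition state.
- A Sharpless epoxidation with D-(−)-diethyl tartrate then gives 13. The C6 carbinol of F4 is the fast-reacting, erythro-forming configuration for this tartrate.

Step 8 (acylation of a crowded alcohol with a bromomethyl acrylate next to an epoxy aldehyde). The fallback sets out from 6 and comes back at 12, and it builds the lactone by carbon–carbon bond formation instead of O-acylation and metathesis.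
- Indium powder and methyl 2-(bromomethyl)acrylate in THF/H2O add to 6 under Felkin–Anh control to give hydroxy ester F5.
- Catalytic TsOH lactonises F5 to methylene lactone F6.
- Sharpless epoxidation with D-(−)-diethyl tartrate gives epoxy lactone F7.
- Br2 at −78 °C adds to the methylene group to give dibromide F8.
- DBU removes HBr toward C7 to give bromobutenolide alcohol F9.
- TEMPO/PhI(OAc)2 oxidises F9 to 12, which is treated with CrCl2 as in step 9.

Step 11 (reductive N–O cleavage beside epoxide, enoate and methylene lactone). The fallback sets out from 15 and comes back at 16, and it replaces reduction by oxidative cleavage followed by ketone reduction.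
- mCPBA oxidises the alkoxyamine nitrogen, and the N-oxide fragments to 9-ketone F10. The three remaining alkenes are all electron-poor and inert to mCPBA.
- Zn(BH4)2 in Et2O at −78 °C reduces the ketone under chelation with the C8 oxygen to the 8,9-anti alcohol 16.

**Further compounds**
F1 | step 9 | enal alcohol, (2E,7R,8R,9S)-9-hydroxy-3,7-dimethyl-8-(TMP-oxy)undeca-2,10-dienal | O=C/C=C(\C)CCC[C@@H](C)[C@@H](ON1C(C)(C)CCCC1(C)C)[C@@H](O)C=C
F2 | step 9 | enal ester, (3S,4R,5R,9E)-5,9-dimethyl-11-oxo-4-(TMP-oxy)undeca-1,9-dien-3-yl 2-(bromomethyl)prop-2-enoate | O=C/C=C(\C)CCC[C@@H](C)[C@@H](ON1C(C)(C)CCCC1(C)C)[C@@H](OC(=O)C(=C)CBr)C=C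
F3 | step 9 | bromobutenolide enal, (2E,7R,8R)-8-[(2S)-4-(bromomethyl)-5-oxo-2,5-dihydrofuran-2-yl]-3,7-dimethyl-8-(TMP-oxy)oct-2-enal | O=C/C=C(\C)CCC[C@@H](C)[C@@H](ON1C(C)(C)CCCC1(C)C)[C@H]2OC(=O)C(CBr)=C2
F4 | step 9 | macrocyclic allylic alcohol, (4E,6S,7R,8S,9R,10R)-6-hydroxy-9-(TMP-oxy)germacra-4,11(13)-dien-12,8-olide | C=C1C(=O)O[C@@H]2[C@H](ON3C(C)(C)CCCC3(C)C)[C@H](C)CCC/C(C)=C/[C@H](O)[C@@H]12
F5 | step 8 | hydroxy ester, methyl (4S,5R,6R,10E)-4,12-dihydroxy-6,10-dimethyl-2-methylidene-5-(TMP-oxy)dodec-10-enoate | OC/C=C(\C)CCC[C@@H](C)[C@@H](ON1C(C)(C)CCCC1(C)C)[C@@H](O)CC(=C)C(=O)OC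
F6 | step 8 | methylene lactone, (5S)-5-[(1R,2R,6E)-8-hydroxy-2,6-dimethyl-1-(TMP-oxy)oct-6-en-1-yl]-3-methylideneoxolan-2-one | OC/C=C(\C)CCC[C@@H](C)[C@@H](ON1C(C)(C)CCCC1(C)C)[C@@H]2CC(=C)C(=O)O2
F7 | step 8 | epoxy lactone, (5S)-5-{(1R,2R)-5-[(2R,3R)-3-(hydroxymethyl)-2-methyloxiran-2-yl]-2-methyl-1-(TMP-oxy)pentyl}-3-methylideneoxolan-2-one | OC[C@H]1O[C@]1(C)CCC[C@@H](C)[C@@H](ON2C(C)(C)CCCC2(C)C)[C@@H]3CC(=C)C(=O)O3
F8 | step 8 | dibromide, (5S)-3-bromo-3-(bromomethyl)-5-{(1R,2R)-5-[(2R,3R)-3-(hydroxymethyl)-2-methyloxiran-2-yl]-2-methyl-1-(TMP-oxy)pentyl}oxolan-2-one (both C3 epimers) | OC[C@H]1O[C@]1(C)CCC[C@@H](C)[C@@H](ON2C(C)(C)CCCC2(C)C)[C@@H]3CC(Br)(CBr)C(=O)O3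
F9 | step 8 | bromobutenolide alcohol, (5S)-3-(bromomethyl)-5-{(1R,2R)-5-[(2R,3R)-3-(hydroxymethyl)-2-methyloxiran-2-yl]-2-methyl-1-(TMP-oxy)pentyl}furan-2(5H)-one | OC[C@H]1O[C@]1(C)CCC[C@@H](C)[C@@H](ON2C(C)(C)CCCC2(C)C)[C@H]3OC(=O)C(CBr)=C3
F10 | step 11 | 9-ketone, (4R,5R,6R,7R,8S,10R)-4,5-epoxy-6-(3-methylbut-2-enoyloxy)-9-oxogermacr-11(13)-en-12,8-olide | C=C1C(=O)O[C@@H]2C(=O)[C@H](C)CCC[C@@]3(C)O[C@@H]3[C@H](OC(=O)C=C(C)C)[C@@H]12
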